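**Plan**
1. The target is epicatechin-(4β→8)-epigallocatechin 3-O-gallate-(4β→8)-epicatechin-(4β→8)-catechin (units 1 to 4 from the top). The retrosynthesis cuts all 21 benzyl ethers, then C4(unit 1)–C8(unit 2), then C4(unit 2)–C8(unit 3), then O1–C2 and C3–C4 of ring C of unit 3 together, and last the galloyl ester of unit 2.
2. Enabling feature: ring C of unit 3 is a 2-aryl-3-oxy-4-arylchroman on a phloroglucinol ring A. Its O1–C8a–C4a–C4 atoms are the skeleton of an o-quinone methide and C2–C3 that of a cis-styrene, so ring C is a hetero-Diels–Alder adduct once the C3 oxygen is carried as boron.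
3. Forward: benzylated 8-lithiocatechin (unit 4) adds to a phloroglucinaldehyde to give a benzhydrol. An acid-catalysed [4+2] reaction with a (Z)-styrylboronate closes ring C of unit 3, and C–B is oxidised to C–OH. The chain then grows at C8 by two cation couplings (galloylated epigallocatechin unit, then epicatechin unit), and hydrogenolysis ends the route.
4. Stereochemistry: units 1, 2 and 4 come from (−)-epicatechin, (−)-epigallocatechin and (+)-catechin. In unit 3 the 2,3-cis relation comes from the Z-alkene, the 3,4-trans relation from the exo mode, and the absolute sense from a chiral Brønsted acid acting on the planar quinone methide, so both carbinol epimers converge.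
5. Both new 4β linkages arise by attack on the C4 cation anti to the C2 aryl group, helped in unit 2 by the 3-O-galloyl group.

Key step: step 8

Assumptions: flavan numbering (O1, C2, C3, C4, C4a, C5 to C8, C8a, B-ring positions primed) is used, and 4β means the face opposite to the C2 aryl group. The enantiomer of the acid that leads to the natural flavan series is used in step 8. The 4β configuration written for the 2-ethoxyethoxy groups is the expected one; either C4 epimer gives the same cation.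

**Step 1**
Reactants: 1 (+)-catechin
Product: 2 5,7,3',4'-tetra-O-benzyl-(+)-catechin
Conditions: BnBr, K2CO3, DMF, 0 °C → rt
Reagents that add atoms: benzyl bromide, BrCc1ccccc1
Why: Williamson ether synthesis in which carbonate deprotonates only the four phenols, so the secondary C3–OH stays free and no stereocentre is touched.

**Step 2**
Reactants: 2 5,7,3',4'-tetra-O-benzyl-(+)-catechin
Product: 3 3,5,7,3',4'-penta-O-benzyl-(+)-catechin
Conditions: NaH, BnBr, Bu4NI (cat.), DMF, 0 °C → rt
Reagents that add atoms: benzyl bromide, BrCc1ccccc1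
Why: Williamson etherification of the C3 alkoxide, which removes the only acidic hydrogen before the organolithium step and leaves C2 and C3 unchanged.

**Step 3**
Reactants: 3 3,5,7,3',4'-penta-O-benzyl-(+)-catechin
Product: 4 8-bromo-3,5,7,3',4'-penta-O-benzyl-(+)-catechin
Conditions: NBS, CH2Cl2, −78 °C → rt
Reagents that add atoms: N-bromosuccinimide, O=C1CCC(=O)N1Br
Why: electrophilic aromatic bromination, which should occur at C8, the most nucleophilic A-ring position of 5,7-dialkoxyflavans.

**Step 4**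
Reactants: 5 2,4,6-trihydroxybenzaldehyde
Product: 6 4,6-bis(benzyloxy)-2-hydroxybenzaldehyde
Conditions: BnBr (2 equiv), K2CO3, DMF, rt
Reagents that add atoms: benzyl bromide, BrCc1ccccc1
Why: regioselective Williamson etherification in which the para hydroxyl and one ortho hydroxyl react, while the second ortho hydroxyl is held back by its hydrogen bond to the formyl group.

**Step 5**
Reactants: 4 8-bromo-3,5,7,3',4'-penta-O-benzyl-(+)-catechin and 6 4,6-bis(benzyloxy)-2-hydroxybenzaldehyde
Product: 9 [4,6-bis(benzyloxy)-2-hydroxyphenyl](3,5,7,3',4'-penta-O-benzylcatechin-8-yl)methanol (both carbinol epimers), via 8-lithio-penta-O-benzylcatechin 7 (not isolated), via sodium phenoxide of the aldehyde 8 (not isolated)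
Conditions: 6, NaH, THF, 0 °C (gives 8); 4, n-BuLi, THF, −78 °C (gives 7); 8 added to 7, −78 → 0 °C; H2O
Reagents that add atoms: none
Why: bromine–lithium exchange followed by 1,2-addition of the aryllithium to the aldehyde, with the phenol deprotonated beforehand so that it cannot quench 7; the carbinol centre forms unselectively, which does not matter because it becomes planar in step 8.

**Step 6**
Reactants: 10 3,4-bis(benzyloxy)benzaldehyde
Product: 11 1,2-bis(benzyloxy)-4-ethynylbenzene
Conditions: dimethyl (1-diazo-2-oxopropyl)phosphonate, K2CO3, MeOH, rt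
Reagents that add atoms: dimethyl (1-diazo-2-oxopropyl)phosphonate, COP(=O)(OC)C(=[N+]=[N-])C(C)=O
Why: Seyferth–Gilbert homologation with the Ohira–Bestmann reagent, which turns a non-enolisable aryl aldehyde into the terminal alkyne under mild base.

**Step 7**
Reactants: 11 1,2-bis(benzyloxy)-4-ethynylbenzene
Product: 12 (Z)-2-[2-(3,4-bis(benzyloxy)phenyl)ethenyl]-4,4,5,5-tetramethyl-1,3,2-dioxaborolane
Conditions: pinacolborane, [RhCl(cod)]2 (cat., cod = 1,5-cyclooctadiene), P(i-Pr)3 (cat.), Et3N, cyclohexane, rt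
Reagents that add atoms: pinacolborane, [H]B1OC(C)(C)C(C)(C)O1
Why: rhodium-catalysed trans-hydroboration of a terminal alkyne through a rhodium vinylidene, which places boron and the aryl group cis and so gives the (Z)-alkenylboronate.

**Step 8**
Reactants: 9 [4,6-bis(benzyloxy)-2-hydroxyphenyl](3,5,7,3',4'-penta-O-benzylcatechin-8-yl)methanol (both carbinol epimers) and 12 (Z)-2-[2-(3,4-bis(benzyloxy)phenyl)ethenyl]-4,4,5,5-tetramethyl-1,3,2-dioxaborolane
Product: 14 3-deoxy-3-(pinacolatoboryl)-5,7,3',4'-tetra-O-benzylepicatechin-(4β→8)-3,5,7,3',4'-penta-O-benzylcatechin (boron cis to the C2 aryl group and trans to the C4 aryl group; 2S,3R,4R in the boron-bearing unit), via o-quinone methide 13 (not isolated)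
Conditions: 12 (2–3 equiv), 3,3'-bis(2,4,6-triisopropylphenyl)-1,1'-binaphthalene-2,2'-diyl N-(trifluoromethanesulfonyl)phosphoramidate (10 mol %; enantiomer chosen for the 2S,3R,4R unit of 14), 5 Å MS, toluene, −20 °C → rt, slow addition of 9
Reagents that add atoms: none
Why: Proposed new method: the acid ionises either carbinol epimer of 9 to the same planar, hydrogen-bonded o-quinone methide 13 (O=C8a–C4a=C4 of the future flavan), which should add the cis-alkene 12 in an inverse-electron-demand hetero-Diels–Alder reaction, the boron-bearing carbon bonding to the methide carbon C4 and the quinone methide oxygen to the benzylic carbon C2; the closest known reaction type is the chiral Brønsted acid-catalysed [4+2] cycloaddition of quinone methides from o-hydroxybenzhydrols with styrenes, which has not been shown with alkenylboronates. Ring C closes by this intermolecular [4+2] event (in the stepwise limit a Michael-type C3–C4 bond formation followed by 6-exo-trig-like capture of the C2 benzylic cation by the phenoxide oxygen). The orientation follows from charge build-up at C2, which is stabilised by the 4-benzyloxyphenyl ring and by the adjacent C–B bond, whereas the reverse orientation would place charge on the carbon next to boron, and closure through O8a and not O5 is secured because O5 is benzylated. C2 and C3 become cis because the Z geometry of 12 is transferred suprafacially, and C3 and C4 become trans because the pinacolboryl group and the di-ortho-substituted aryl group on C4 should lie anti across the first-formed C3–C4 bond (alkene substituents exo). The absolute sense at all three new centres comes from the chiral phosphoramidate anion shielding one face of 13, which makes the step stereoconvergent with respect to the carbinol centre of 9. The step needs the cycloaddition to outrun Friedel–Crafts self-condensation of 13 at the free positions of its own phloroglucinol ring, which the excess of 12 and the slow addition of 9 should secure.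

**Step 9**
Reactants: 14 3-deoxy-3-(pinacolatoboryl)-5,7,3',4'-tetra-O-benzylepicatechin-(4β→8)-3,5,7,3',4'-penta-O-benzylcatechin
Product: 15 5,7,3',4'-tetra-O-benzylepicatechin-(4β→8)-3,5,7,3',4'-penta-O-benzylcatechin
Conditions: H2O2 (30% aq.), NaOH, THF/H2O, 0 °C → rt
Reagents that add atoms: hydrogen peroxide, OO
Why: oxidation of the C–B bond by alkaline hydrogen peroxide, in which carbon migrates from boron to oxygen with retention, so the C3–OH ends up cis to the C2 aryl group (2R,3R,4R unit).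

**Step 10**
Reactants: 16 (−)-epigallocatechin
Product: 17 5,7,3',4',5'-penta-O-benzyl-(−)-epigallocatechin
Conditions: BnBr (5.5 equiv), K2CO3, degassed DMF, argon, 0 °C → rt
Reagents that add atoms: benzyl bromide, BrCc1ccccc1
Why: Williamson ether synthesis in which carbonate deprotonates only the five phenols, so the secondary C3–OH stays free for the esterification, while exclusion of air protects the pyrogallol ring and neither stereocentre is touched.

**Step 11**
Reactants: 17 5,7,3',4',5'-penta-O-benzyl-(−)-epigallocatechin and 18 3,4,5-tris(benzyloxy)benzoic acid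
Product: 19 octa-O-benzyl-EGCG [5,7,3',4',5'-penta-O-benzyl-(−)-epigallocatechin 3-O-(3,4,5-tri-O-benzylgallate)]
Conditions: DCC, DMAP (cat.), CH2Cl2, 0 °C → rt
Reagents that add atoms: none
Why: Steglich esterification, in which the carbodiimide-activated acid is passed by DMAP to the axial C3–OH with retention at C3, since the C–O bond of the alcohol is not broken.

**Step 12**
Reactants: 19 octa-O-benzyl-EGCG
Product: 20 4β-(2-ethoxyethoxy)-octa-O-benzyl-EGCG
Conditions: DDQ, 2-ethoxyethanol, CH2Cl2, rt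
Reagents that add atoms: 2-ethoxyethanol, CCOCCO
Why: DDQ-mediated benzylic oxidation, in which hydride abstraction from C4 gives a cation stabilised by the A-ring oxygens that the alcohol traps on the face anti to the C2 aryl group.

**Step 13**
Reactants: 20 4β-(2-ethoxyethoxy)-octa-O-benzyl-EGCG and 15 5,7,3',4'-tetra-O-benzylepicatechin-(4β→8)-3,5,7,3',4'-penta-O-benzylcatechin
Product: 21 octa-O-benzyl-EGCG-(4β→8)-5,7,3',4'-tetra-O-benzylepicatechin-(4β→8)-3,5,7,3',4'-penta-O-benzylcatechin
Conditions: TMSOTf (0.2 equiv), CH2Cl2, −78 → −40 °C; 15 in excess (recovered), 20 added slowly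
Reagents that add atoms: none
Why: Lewis acid-promoted Friedel–Crafts-type interflavan coupling in which the C4 cation of 20 is attacked by C8 of the upper unit of 15 on the β face, anti to the C2 aryl group and to the participating 3-O-galloyl group, giving the 3,4-trans (4β) linkage.

**Step 14**
Reactants: 22 (−)-epicatechin
Product: 23 5,7,3',4'-tetra-O-benzyl-(−)-epicatechin
Conditions: BnBr, K2CO3, DMF, 0 °C → rt
Reagents that add atoms: benzyl bromide, BrCc1ccccc1
Why: Williamson etherification of the four phenols only, as in step 1.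

**Step 15**
Reactants: 23 5,7,3',4'-tetra-O-benzyl-(−)-epicatechin
Product: 24 4β-(2-ethoxyethoxy)-5,7,3',4'-tetra-O-benzylepicatechin (2R,3R,4S)
Conditions: DDQ, 2-ethoxyethanol, CH2Cl2, rt
Reagents that add atoms: 2-ethoxyethanol, CCOCCO
Why: DDQ-mediated benzylic oxidation at C4 with trapping of the cation by the alcohol anti to the C2 aryl group, as in step 12.

**Step 16**
Reactants: 24 4β-(2-ethoxyethoxy)-5,7,3',4'-tetra-O-benzylepicatechin and 21 octa-O-benzyl-EGCG-(4β→8)-tetra-O-benzylepicatechin-(4β→8)-penta-O-benzylcatechin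
Product: 25 5,7,3',4'-tetra-O-benzylepicatechin-(4β→8)-octa-O-benzyl-EGCG-(4β→8)-5,7,3',4'-tetra-O-benzylepicatechin-(4β→8)-3,5,7,3',4'-penta-O-benzylcatechin
Conditions: TMSOTf (0.2 equiv), CH2Cl2, −78 → −40 °C; 24 added slowly
Reagents that add atoms: none
Why: Lewis acid-promoted interflavan coupling in which the C4 cation of 24 is attacked by C8 of the top unit of 21, the most reactive A-ring position, on the β face anti to the C2 aryl group and the C3 hydroxyl, giving the 4β linkage.

**Step 17**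
Reactants: 25 the 21-fold O-benzylated tetramer
Product: 26 epicatechin-(4β→8)-epigallocatechin 3-O-gallate-(4β→8)-epicatechin-(4β→8)-catechin (target)
Conditions: H2 (1 atm), Pd(OH)2/C, THF/MeOH/H2O, rt
Reagents that add atoms: none
Why: catalytic hydrogenolysis cleaves all 21 benzyl ethers under neutral conditions that should leave the galloyl ester, the interflavan bonds and every stereocentre untouched.

**Compound list**
1 | (+)-catechin (2R,3S) | c1c(O)cc(O)c2c1O[C@H](c1ccc(O)c(O)c1)[C@@H](O)C2 | starting material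
2 | 5,7,3',4'-tetra-O-benzyl-(+)-catechin | c1c(OCc3ccccc3)cc(OCc3ccccc3)c2c1O[C@H](c1ccc(OCc3ccccc3)c(OCc3ccccc3)c1)[C@@H](O)C2 | intermediate
3 | 3,5,7,3',4'-penta-O-benzyl-(+)-catechin | c1c(OCc3ccccc3)cc(OCc3ccccc3)c2c1O[C@H](c1ccc(OCc3ccccc3)c(OCc3ccccc3)c1)[C@@H](OCc3ccccc3)C2 | intermediate
4 | 8-bromo-3,5,7,3',4'-penta-O-benzyl-(+)-catechin | Brc1c(OCc3ccccc3)cc(OCc3ccccc3)c2c1O[C@H](c1ccc(OCc3ccccc3)c(OCc3ccccc3)c1)[C@@H](OCc3ccccc3)C2 | intermediate
5 | 2,4,6-trihydroxybenzaldehyde | O=Cc1c(O)cc(O)cc1O | starting material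
6 | 4,6-bis(benzyloxy)-2-hydroxybenzaldehyde | O=Cc1c(O)cc(OCc2ccccc2)cc1OCc1ccccc1 | intermediate
7 | 8-lithio-3,5,7,3',4'-penta-O-benzylcatechin | [Li]c1c(OCc3ccccc3)cc(OCc3ccccc3)c2c1O[C@H](c1ccc(OCc3ccccc3)c(OCc3ccccc3)c1)[C@@H](OCc3ccccc3)C2 | intermediate
8 | sodium 3,5-bis(benzyloxy)-2-formylphenoxide | [Na+].[O-]c1cc(OCc2ccccc2)cc(OCc2ccccc2)c1C=O | intermediate
9 | [4,6-bis(benzyloxy)-2-hydroxyphenyl](3,5,7,3',4'-penta-O-benzylcatechin-8-yl)methanol, both carbinol epimers | OC(c1c(O)cc(OCc3ccccc3)cc1OCc3ccccc3)c1c(OCc3ccccc3)cc(OCc3ccccc3)c2c1O[C@H](c1ccc(OCc3ccccc3)c(OCc3ccccc3)c1)[C@@H](OCc3ccccc3)C2 | intermediate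
10 | 3,4-bis(benzyloxy)benzaldehyde | O=Cc1ccc(OCc2ccccc2)c(OCc2ccccc2)c1 | starting material
11 | 1,2-bis(benzyloxy)-4-ethynylbenzene | C#Cc1ccc(OCc2ccccc2)c(OCc2ccccc2)c1 | intermediate
12 | (Z)-2-[2-(3,4-bis(benzyloxy)phenyl)ethenyl]-4,4,5,5-tetramethyl-1,3,2-dioxaborolane | CC1(C)OB(/C=C\c2ccc(OCc3ccccc3)c(OCc3ccccc3)c2)OC1(C)C | intermediate
13 | o-quinone methide: 3,5-bis(benzyloxy)-6-[(3,5,7,3',4'-penta-O-benzylcatechin-8-yl)methylidene]cyclohexa-2,4-dien-1-one, alkene geometry not fixed | O=C1C=C(OCc3ccccc3)C=C(OCc3ccccc3)C1=Cc1c(OCc3ccccc3)cc(OCc3ccccc3)c2c1O[C@H](c1ccc(OCc3ccccc3)c(OCc3ccccc3)c1)[C@@H](OCc3ccccc3)C2 | intermediate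
14 | 3-deoxy-3-(pinacolatoboryl)-5,7,3',4'-tetra-O-benzylepicatechin-(4β→8)-3,5,7,3',4'-penta-O-benzylcatechin; boron cis to the C2 aryl group, trans to the C4 aryl group | c1c(OCc3ccccc3)cc(OCc3ccccc3)c2c1O[C@H](c1ccc(OCc3ccccc3)c(OCc3ccccc3)c1)[C@H](B1OC(C)(C)C(C)(C)O1)[C@H]2c1c(OCc3ccccc3)cc(OCc3ccccc3)c2c1O[C@H](c1ccc(OCc3ccccc3)c(OCc3ccccc3)c1)[C@@H](OCc3ccccc3)C2 | intermediate
15 | 5,7,3',4'-tetra-O-benzylepicatechin-(4β→8)-3,5,7,3',4'-penta-O-benzylcatechin | c1c(OCc3ccccc3)cc(OCc3ccccc3)c2c1O[C@H](c1ccc(OCc3ccccc3)c(OCc3ccccc3)c1)[C@H](O)[C@H]2c1c(OCc3ccccc3)cc(OCc3ccccc3)c2c1O[C@H](c1ccc(OCc3ccccc3)c(OCc3ccccc3)c1)[C@@H](OCc3ccccc3)C2 | intermediate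
16 | (−)-epigallocatechin (2R,3R) | O[C@@H]1Cc2c(O)cc(O)cc2O[C@@H]1c1cc(O)c(O)c(O)c1 | starting material
17 | 5,7,3',4',5'-penta-O-benzyl-(−)-epigallocatechin | O[C@@H]1Cc2c(OCc3ccccc3)cc(OCc3ccccc3)cc2O[C@@H]1c1cc(OCc3ccccc3)c(OCc3ccccc3)c(OCc3ccccc3)c1 | intermediate
18 | 3,4,5-tris(benzyloxy)benzoic acid | OC(=O)c1cc(OCc2ccccc2)c(OCc2ccccc2)c(OCc2ccccc2)c1 | starting material
19 | octa-O-benzyl-EGCG | O=C(O[C@@H]1Cc2c(OCc3ccccc3)cc(OCc3ccccc3)cc2O[C@@H]1c1cc(OCc3ccccc3)c(OCc3ccccc3)c(OCc3ccccc3)c1)c1cc(OCc3ccccc3)c(OCc3ccccc3)c(OCc3ccccc3)c1 | intermediate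
20 | 4β-(2-ethoxyethoxy)-octa-O-benzyl-EGCG | O=C(O[C@@H]1[C@@H](OCCOCC)c2c(OCc3ccccc3)cc(OCc3ccccc3)cc2O[C@@H]1c1cc(OCc3ccccc3)c(OCc3ccccc3)c(OCc3ccccc3)c1)c1cc(OCc3ccccc3)c(OCc3ccccc3)c(OCc3ccccc3)c1 | intermediate
21 | octa-O-benzyl-EGCG-(4β→8)-5,7,3',4'-tetra-O-benzylepicatechin-(4β→8)-3,5,7,3',4'-penta-O-benzylcatechin | O=C(O[C@@H]1[C@@H](c2c(OCc5ccccc5)cc(OCc5ccccc5)c3c2O[C@H](c2ccc(OCc5ccccc5)c(OCc5ccccc5)c2)[C@H](O)[C@H]3c2c(OCc5ccccc5)cc(OCc5ccccc5)c3c2O[C@H](c2ccc(OCc5ccccc5)c(OCc5ccccc5)c2)[C@@H](OCc5ccccc5)C3)c2c(OCc5ccccc5)cc(OCc5ccccc5)cc2O[C@@H]1c1cc(OCc5ccccc5)c(OCc5ccccc5)c(OCc5ccccc5)c1)c1cc(OCc5ccccc5)c(OCc5ccccc5)c(OCc5ccccc5)c1 | intermediate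
22 | (−)-epicatechin (2R,3R) | c1c(O)cc(O)c2c1O[C@H](c1ccc(O)c(O)c1)[C@H](O)C2 | starting material
23 | 5,7,3',4'-tetra-O-benzyl-(−)-epicatechin | c1c(OCc3ccccc3)cc(OCc3ccccc3)c2c1O[C@H](c1ccc(OCc3ccccc3)c(OCc3ccccc3)c1)[C@H](O)C2 | intermediate
24 | 4β-(2-ethoxyethoxy)-5,7,3',4'-tetra-O-benzylepicatechin | c1c(OCc3ccccc3)cc(OCc3ccccc3)c2c1O[C@H](c1ccc(OCc3ccccc3)c(OCc3ccccc3)c1)[C@H](O)[C@H]2OCCOCC | intermediate
25 | 5,7,3',4'-tetra-O-benzylepicatechin-(4β→8)-octa-O-benzyl-EGCG-(4β→8)-5,7,3',4'-tetra-O-benzylepicatechin-(4β→8)-3,5,7,3',4'-penta-O-benzylcatechin | O=C(O[C@@H]1[C@@H](c2c(OCc5ccccc5)cc(OCc5ccccc5)c3c2O[C@H](c2ccc(OCc5ccccc5)c(OCc5ccccc5)c2)[C@H](O)[C@H]3c2c(OCc5ccccc5)cc(OCc5ccccc5)c3c2O[C@H](c2ccc(OCc5ccccc5)c(OCc5ccccc5)c2)[C@@H](OCc5ccccc5)C3)c2c(OCc5ccccc5)cc(OCc5ccccc5)c([C@H]3c4c(OCc5ccccc5)cc(OCc5ccccc5)cc4O[C@H](c4ccc(OCc5ccccc5)c(OCc5ccccc5)c4)[C@@H]3O)c2O[C@@H]1c1cc(OCc5ccccc5)c(OCc5ccccc5)c(OCc5ccccc5)c1)c1cc(OCc5ccccc5)c(OCc5ccccc5)c(OCc5ccccc5)c1 | intermediate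
26 | epicatechin-(4β→8)-epigallocatechin 3-O-gallate-(4β→8)-epicatechin-(4β→8)-catechin | O=C(O[C@@H]1[C@@H](c2c(O)cc(O)c3c2O[C@H](c2ccc(O)c(O)c2)[C@H](O)[C@H]3c2c(O)cc(O)c3c2O[C@H](c2ccc(O)c(O)c2)[C@@H](O)C3)c2c(O)cc(O)c([C@H]3c4c(O)cc(O)cc4O[C@H](c4ccc(O)c(O)c4)[C@@H]3O)c2O[C@@H]1c1cc(O)c(O)c(O)c1)c1cc(O)c(O)c(O)c1 | target

**Count**
Total steps: 17. Longest linear sequence: 9 steps (1, 2, 3, 5, 8, 9, 13, 16, 17).

**Steps most likely to fail**

Step 8 (bears the label). The hindered, weakly nucleophilic alkenylboronate may trap the strongly stabilised, di-ortho-substituted quinone methide too slowly, so that Friedel–Crafts self-condensation takes over. The acid may also isomerise the Z-alkene, or a long-lived benzylic cation may lose the cis relation or lose boron; facial or exo selectivity may be poor. The fallback uses known chemistry and gives up the cycloaddition: the C4–C8 bond between units 3 and 4 is made by the established Lewis acid-promoted interflavan coupling. It sets out from 3 and 24 (the latter made in steps 14 and 15). Compound 24 is ionised with TMSOTf in CH2Cl2 at −78 °C in the presence of an excess of 3, and attack of C8 of 3 on the β face of the C4 cation should give 15 directly, where the route is rejoined. Steps 3 to 9 are then not needed, and no compound outside the list is made (F0).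

Step 16. The cation from 24 may attack other free A-ring positions of the trimer (the C6 positions) or another molecule of 24, which would give regioisomers and higher oligomers. The fallback changes the order of bond formation to a dimer-plus-dimer union and sets out from 24, 19 and 15. Compound 24 is coupled (TMSOTf, CH2Cl2, −78 °C) with an excess of 19, which has only one reactive A ring, to give 5,7,3',4'-tetra-O-benzylepicatechin-(4β→8)-octa-O-benzyl-EGCG F1. DDQ and 2-ethoxyethanol then oxidise its only remaining C4 methylene to the 4β-(2-ethoxyethoxy) derivative of the dimer F2. TMSOTf-promoted coupling of F2 with 15 at C8 of its upper unit should give 25, where the route is rejoined; steps 12 and 13 are then not needed.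

Step 5. Proton transfer or sluggish addition of the hindered aryllithium to the deactivated, poorly soluble phenoxide aldehyde may leave the addition incomplete. The fallback avoids the phenoxide and sets out from 6 and 4. The phenol of 6 is protected with allyl bromide and K2CO3 in DMF to give 2-(allyloxy)-4,6-bis(benzyloxy)benzaldehyde F3. Aryllithium 7 (from 4 and n-BuLi, THF, −78 °C) is added to F3 to give the allyl-protected benzhydrol [2-(allyloxy)-4,6-bis(benzyloxy)phenyl](3,5,7,3',4'-penta-O-benzylcatechin-8-yl)methanol F4. The allyl group is then removed under neutral conditions with Pd(PPh3)4 (zerovalent palladium) and morpholine in THF, which should give 9, where the route is rejoined.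

**Further compounds**
F0 | step 8 | none | none
F1 | step 16 | 5,7,3',4'-tetra-O-benzylepicatechin-(4β→8)-octa-O-benzyl-EGCG | O=C(O[C@@H]1Cc2c(OCc5ccccc5)cc(OCc5ccccc5)c([C@H]3c4c(OCc5ccccc5)cc(OCc5ccccc5)cc4O[C@H](c4ccc(OCc5ccccc5)c(OCc5ccccc5)c4)[C@@H]3O)c2O[C@@H]1c1cc(OCc5ccccc5)c(OCc5ccccc5)c(OCc5ccccc5)c1)c1cc(OCc5ccccc5)c(OCc5ccccc5)c(OCc5ccccc5)c1
F2 | step 16 | 5,7,3',4'-tetra-O-benzylepicatechin-(4β→8)-[4β-(2-ethoxyethoxy)-octa-O-benzyl-EGCG] | O=C(O[C@@H]1[C@@H](OCCOCC)c2c(OCc5ccccc5)cc(OCc5ccccc5)c([C@H]3c4c(OCc5ccccc5)cc(OCc5ccccc5)cc4O[C@H](c4ccc(OCc5ccccc5)c(OCc5ccccc5)c4)[C@@H]3O)c2O[C@@H]1c1cc(OCc5ccccc5)c(OCc5ccccc5)c(OCc5ccccc5)c1)c1cc(OCc5ccccc5)c(OCc5ccccc5)c(OCc5ccccc5)c1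
F3 | step 5 | 2-(allyloxy)-4,6-bis(benzyloxy)benzaldehyde | O=Cc1c(OCC=C)cc(OCc2ccccc2)cc1OCc1ccccc1
F4 | step 5 | [2-(allyloxy)-4,6-bis(benzyloxy)phenyl](3,5,7,3',4'-penta-O-benzylcatechin-8-yl)methanol, both carbinol epimers | OC(c1c(OCC=C)cc(OCc3ccccc3)cc1OCc3ccccc3)c1c(OCc3ccccc3)cc(OCc3ccccc3)c2c1O[C@H](c1ccc(OCc3ccccc3)c(OCc3ccccc3)c1)[C@@H](OCc3ccccc3)C2
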